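I will reckon this flask by one clock, and I choose the half-life of free monomer while chains grow.

| flask | free monomer | initiator | remark | time |
|---|---|---|---|---|
| delta | 0.050 M | 1 mol% | run made earlier |  |
| gamma | 0.20 M | 1 mol% | run made earlier |  |
| eta | 0.10 M | 0.5 mol% | run made earlier |  |
| flask | 0.10 M | 1 mol% |  | 4.0 h |

| run | time / h | monomer in chains / % | free monomer / % |
|---|---|---|---|
| delta | 0.250 | 2.0 | 99.7 |
| delta | 0.500 | 5.3 | 95.3 |
| delta | 0.833 | 12.7 | 88.8 |
| delta | 1.50 | 27.8 | 69.3 |
| delta | 3.00 | 62.5 | 37.5 |
| gamma | 0.250 | 14.2 | 82.4 |
| gamma | 0.833 | 68.9 | 33.2 |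
| gamma | 1.33 | 86.9 | 12.5 |
| gamma | 2.50 | 98.3 | 1.4 |
| gamma | 3.00 | 99.7 | 0.6 |
| eta | 0.250 | 3.8 | 98.9 |
| eta | 0.833 | 17.7 | 81.3 |
| eta | 1.33 | 33.9 | 64.3 |
| eta | 2.50 | 65.2 | 36.2 |
| eta | 3.00 | 74.2 | 27.6 |

(standard deviation of a reading: 1 percentage point)

- average number of monomer units in a chain (chains begun, living or dead) at 4.0 h
- part of the free monomer that has reacted at 4.0 h

- the average divides the monomer in chains by the number of chains begun, living and dead together
- the earlier runs do not show the number of chains; that part of a forecast is a guess

Does the late decay follow free monomer or initiator? The slope of ln c(free monomer) reads 0.506 h⁻¹ in eta and 0.409 h⁻¹ in delta, which has the same c(initiator) and half the free monomer. Gamma, with 4.00 times eta's c(initiator), reads 1.97 h⁻¹, or 3.89 times eta. So I treat the decay as pseudo-first-order, with a slope of 1010 M⁻¹ h⁻¹ times c(initiator).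

For the flask, the growth half-life, the time in which free monomer halves once the charged initiator has begun its chains, is 0.684 h.

When does this clock start? Eta has the flask's free monomer, and extending its late slope back gives a lag of 0.458 h, which I assume holds for the flask.

How many half-lives then fit? There are 5.18, which leaves 2.77% of the free monomer, so I expect c near 97.2%. The runs do not show chains, so my dp is a guess: 97.2, if every charged initiator began one chain.

The forecast gives a dp of 98, just above my guess, and a c of 96.5%, just below mine, reasoning that “The slope therefore follows initiator concentration”.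

The flask gives a dp of 111 and a c of 96.8%.

    free monomer + living end → monomer in chains + living end, rate k1*[living end]*[free monomer] (k = 0.320 M⁻¹ s⁻¹)
    free monomer + initiator → living end + monomer in chains (k = 0.00420 M⁻¹ s⁻¹)
    initiator + monomer in chains → spent initiator (k = 2.60 × 10⁻⁴ M⁻¹ s⁻¹)

At 4.00 h in the flask, free monomer has a half-life of 0.69 h by growth, beside the 0.684 h I reckoned from the charge of initiator, and 21 d by the step that begins chains, so growth uses it 720 times as fast. For the neighbour flask with 0.4 mol% of initiator, my half-life becomes 1.71 h, which with the same lag leaves 23.8% of the free monomer, and that neighbour holds 23% at 4.00 h.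

The runs were generated by integration from invented constants; scatter was added.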